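**Plan**
- Cuts: the aryl O–Si bonds and the ketal are protecting-group operations; the C4 and C8 methylenes go back to lactone carbonyls; the bis-lactone is then cut at C1–C2 and C5–C6 (aldol) and at O3–C4 and O7–C8 (acyl–oxygen).
- Enabling feature: C8–C1(OH)–C5(OH)–C4 of the 3,7-dioxabicyclo[3.3.0]octane is the carbon chain of tartaric acid (C4, C8 = carboxyl carbons). Each carbinol hydrogen is replaced by an ArCH–O unit (C2, C6), so the core is a tartrate acetonide plus two aryl aldehydes.
- Forward: the dioxolane is made first; ring C1–C2–O3–C4–C5 and then ring C5–C6–O7–C8–C1 close around it as γ-lactones in one flask; both C=O are reduced to CH2, then the ketal and silyl ethers are removed.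
- Stereochemistry: C1 and C5 come from (S,S)-tartrate with retention (resident dioxolane centre, then cis ring fusion); C2 and C6 (aryl exo) come from reversible aldol addition funnelled through lactonisation.

Key step: step 3

Remark: all bicyclic compounds are numbered as 3,7-dioxabicyclo[3.3.0]octanes (C1, C5 bridgeheads; C2, C6 ArCH; C4, C8 carboxyl-derived carbons). The target is taken as the C2-symmetric (1S,2R,5S,6R) isomer with both aryl groups exo, i.e. cis to the bridgehead oxygen of their ring. LDA is used as the commercial solution.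

**Route**

Step 1
Reactants: 1 dimethyl D-tartrate [dimethyl (2S,3S)-2,3-dihydroxybutanedioate]
Product: 2 dimethyl (4S,5S)-2,2-dimethyl-1,3-dioxolane-4,5-dicarboxylate
Conditions: Me2C(OMe)2, TsOH·H2O (cat.), cyclohexane, reflux, MeOH distilled off
Reagents that add atoms: 2,2-dimethoxypropane, CC(C)(OC)OC
Why: Acid-catalysed transketalisation of the threo-diol gives the trans-dioxolane without touching either stereocentre, and removal of methanol drives it to completion.

Step 2
Reactants: 3 vanillin (4-hydroxy-3-methoxybenzaldehyde)
Product: 4 3-methoxy-4-(triisopropylsilyloxy)benzaldehyde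
Conditions: TIPSCl, imidazole, DMF, 0 °C → rt
Reagents that add atoms: triisopropylsilyl chloride, CC(C)[Si](Cl)(C(C)C)C(C)C
Why: Imidazole-promoted O-silylation of the phenol; the bulky TIPS group is chosen so that the aryl silyl ether withstands the lithium methoxide released in step 3 and the acids of steps 5 and 6.

Step 3
Reactants: 2 dimethyl (4S,5S)-2,2-dimethyl-1,3-dioxolane-4,5-dicarboxylate; 4 3-methoxy-4-(triisopropylsilyloxy)benzaldehyde (2 equiv in two portions)
Product: 6 acetonide-bridged exo,exo-diaryl bis-lactone (1S,2R,5S,6R)-1,5-(isopropylidenedioxy)-2,6-bis[3-methoxy-4-(triisopropylsilyloxy)phenyl]-3,7-dioxabicyclo[3.3.0]octane-4,8-dione, via mono-lactone methyl ester 5 (not isolated)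
Conditions: LDA (1.1 equiv), THF–DMPU, −78 °C; 4 (1.0 equiv), −78 → −30 °C; recool to −78 °C, LDA (1.2 equiv); 4 (1.2 equiv), −78 → −20 °C; AcOH
Reagents that add atoms: none
Why: LDA converts 2 into the dioxolane ester enolate, which undergoes lithium aldol addition to 4 at C1; the C2 alkoxide then attacks the C5 ester lying cis to it on the dioxolane and expels methoxide (5-exo-trig acyl substitution) to close the first γ-lactone (5), and the second LDA charge enolises the remaining C5–H of 5 so that the same aldol/5-exo-trig lactonisation onto the C1 ester closes the second γ-lactone and completes the tetraoxa[3.3.3]propellane 6. The closest known chemistry is the stereoretentive alkylation and aldol addition of tartrate acetonide enolates (self-regeneration of stereocentres), combined with the aldolate-to-γ-lactone closure familiar from succinate aldols and an ordinary lactone-enolate aldol. C1 is set by the resident C5 centre: as in alkylations of this enolate the electrophile enters syn to the neighbouring ester so that the two esters stay trans, and an adduct formed on the other face cannot reach an ester and reverts by retro-aldol; C5 is set by ring fusion, because the enolate of 5 can only be attacked on the face that keeps the bicycle cis-fused, which is also the face that places C6 next to the C1 ester it must acylate. C2 and C6 are set under Curtin–Hammett conditions: aldol addition is reversible whereas loss of methoxide is practically not, and ring closure should be faster for the epimer whose aryl group avoids the neighbouring carbon substituent (CO2Me on C1, then the lactone carbonyl on C5) and sits syn to the dioxolane oxygen, which is exo in the target. The step also needs addition to outrun β-elimination of the dioxolane oxygen; in both enolates the β C–O bond is held by the ring close to the nodal plane of the π system, and generation at −78 °C with immediate trapping should keep ring-opening at bay.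

Step 4
Reactants: 6 acetonide-bridged bis-lactone
Product: 7 bis-lactol (1S,2R,5S,6R)-1,5-(isopropylidenedioxy)-2,6-bis[3-methoxy-4-(triisopropylsilyloxy)phenyl]-3,7-dioxabicyclo[3.3.0]octane-4,8-diol (anomer mixture at C4 and C8)
Conditions: DIBAL-H (2.5 equiv), CH2Cl2, −78 °C; Rochelle salt
Reagents that add atoms: none
Why: Partial reduction of lactones with DIBAL-H: at −78 °C the aluminium hemiacetalate, here chelated by the adjacent dioxolane oxygen, persists until work-up so that reduction stops at the lactol; the silyl ethers and the ketal are inert, and the new hemiacetal centres disappear in step 5.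

Step 5
Reactants: 7 bis-lactol
Product: 8 (1S,2R,5S,6R)-1,5-(isopropylidenedioxy)-2,6-bis[3-methoxy-4-(triisopropylsilyloxy)phenyl]-3,7-dioxabicyclo[3.3.0]octane
Conditions: Et3SiH, BF3·OEt2, CH2Cl2, −78 → −40 °C; NaHCO3
Reagents that add atoms: none
Why: Ionic hydrogenation of lactols: BF3 ionises each hemiacetal to a five-membered oxocarbenium ion that Et3SiH reduces to CH2 (the reduction used for isopropylidene-protected furanose lactols and for aryl-substituted furofuran lactols), and the low temperature should keep the ketal and the benzylic C–O bonds from ionising; no stereocentre is formed.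

Step 6
Reactants: 8 acetonide-protected bis-silyl furofuran
Product: 9 (1S,2R,5S,6R)-2,6-bis[3-methoxy-4-(triisopropylsilyloxy)phenyl]-3,7-dioxabicyclo[3.3.0]octane-1,5-diol
Conditions: AcOH–H2O (4:1), 60 °C
Reagents that add atoms: none
Why: Acid-catalysed ketal hydrolysis: in weak aqueous acid the 2-alkoxy-2-propyl cation forms far more easily than a benzylic cation from the ring ethers, so C2 and C6 should keep their configuration, and aryl TIPS ethers are stable to aqueous acetic acid.

Step 7
Reactants: 9 bis-silyl diol
Product: 10 prinsepiol, (1S,2R,5S,6R)-2,6-bis(4-hydroxy-3-methoxyphenyl)-3,7-dioxabicyclo[3.3.0]octane-1,5-diol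
Conditions: TBAF, AcOH, THF, 0 °C
Reagents that add atoms: none
Why: Fluoride-mediated desilylation: aryl silyl ethers are cleaved quickly through Si–F bond formation, and the acetic acid buffer keeps the phenols from standing as phenoxides that could open the benzylic ethers via quinone methides, so all four stereocentres are retained.

**Compound list**
1 | dimethyl D-tartrate, dimethyl (2S,3S)-2,3-dihydroxybutanedioate | O[C@H](C(=O)OC)[C@H](O)C(=O)OC | starting material
2 | dimethyl (4S,5S)-2,2-dimethyl-1,3-dioxolane-4,5-dicarboxylate | COC(=O)[C@H]1OC(C)(C)O[C@@H]1C(=O)OC | intermediate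
3 | vanillin | COc1cc(C=O)ccc1O | starting material
4 | 3-methoxy-4-(triisopropylsilyloxy)benzaldehyde | COc1cc(C=O)ccc1O[Si](C(C)C)(C(C)C)C(C)C | intermediate
5 | mono-lactone methyl ester, methyl (3aS,4R,6aS)-4-[3-methoxy-4-(triisopropylsilyloxy)phenyl]-2,2-dimethyl-6-oxodihydrofuro[3,4-d][1,3]dioxole-3a(4H)-carboxylate (γ-lactone C1–C2–O3–C4–C5 cis-fused to the dioxolane; CO2Me on C1, aryl on C2 cis to the dioxolane oxygen, H on C5) | COc1cc([C@H]2OC(=O)[C@H]3OC(C)(C)O[C@@]23C(=O)OC)ccc1O[Si](C(C)C)(C(C)C)C(C)C | intermediate
6 | (1S,2R,5S,6R)-1,5-(isopropylidenedioxy)-2,6-bis[3-methoxy-4-(triisopropylsilyloxy)phenyl]-3,7-dioxabicyclo[3.3.0]octane-4,8-dione | COc1cc([C@H]2OC(=O)[C@]3(OC(C)(C)O4)[C@@H](c5ccc(O[Si](C(C)C)(C(C)C)C(C)C)c(OC)c5)OC(=O)[C@]234)ccc1O[Si](C(C)C)(C(C)C)C(C)C | intermediate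
7 | (1S,2R,5S,6R)-1,5-(isopropylidenedioxy)-2,6-bis[3-methoxy-4-(triisopropylsilyloxy)phenyl]-3,7-dioxabicyclo[3.3.0]octane-4,8-diol, anomer mixture | COc1cc([C@H]2OC(O)[C@]3(OC(C)(C)O4)[C@@H](c5ccc(O[Si](C(C)C)(C(C)C)C(C)C)c(OC)c5)OC(O)[C@]234)ccc1O[Si](C(C)C)(C(C)C)C(C)C | intermediate
8 | (1S,2R,5S,6R)-1,5-(isopropylidenedioxy)-2,6-bis[3-methoxy-4-(triisopropylsilyloxy)phenyl]-3,7-dioxabicyclo[3.3.0]octane | COc1cc([C@H]2OC[C@]3(OC(C)(C)O4)[C@@H](c5ccc(O[Si](C(C)C)(C(C)C)C(C)C)c(OC)c5)OC[C@]234)ccc1O[Si](C(C)C)(C(C)C)C(C)C | intermediate
9 | (1S,2R,5S,6R)-2,6-bis[3-methoxy-4-(triisopropylsilyloxy)phenyl]-3,7-dioxabicyclo[3.3.0]octane-1,5-diol | COc1cc([C@H]2OC[C@]3(O)[C@@H](c4ccc(O[Si](C(C)C)(C(C)C)C(C)C)c(OC)c4)OC[C@]23O)ccc1O[Si](C(C)C)(C(C)C)C(C)C | intermediate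
10 | prinsepiol | COc1cc([C@H]2OC[C@]3(O)[C@@H](c4ccc(O)c(OC)c4)OC[C@]23O)ccc1O | target

**Count**
Total steps: 7. Longest linear sequence: 6 steps (steps 1, 3, 4, 5, 6, 7 from dimethyl D-tartrate); step 2 is a one-step side branch.

**Steps most likely to fail**

Step 3. The configuration at the aryl-bearing carbons C2 and C6 may be controlled incompletely, because the preference for exo-aryl ring closure rests on a modest steric difference; the enolates may also be partly lost to β-elimination. The fallback sets out from 6, taken as whatever C2/C6 epimer mixture step 3 delivers. LiAlH4 in THF at 0 °C opens both lactones to the acetonide tetraol F1, which has mixed benzylic configuration and untouched C1/C5. Catalytic camphorsulfonic acid in CH2Cl2 (0 °C → rt, molecular sieves) then ionises each p-silyloxybenzylic alcohol, and the primary hydroxyl on the other dioxolane carbon, which lies cis to it, captures the cation in a five-membered ring closure. This is the classical cationic furofuran cyclisation. Because the benzylic C–O bond forms reversibly, the epimers should converge on the exo-aryl arrangement. The sequence rejoins the route at 8 and skips 7.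

Step 5. The oxocarbenium ions or the product may ionise at the electron-rich benzylic C–O bonds, causing epimerisation at C2/C6 or over-reduction to benzyl groups, and the ketal may be opened reductively. The fallback sets out from 7 and avoids cations altogether. NaBH4 in THF–MeOH at 0 °C reduces the lactols through their hydroxy-aldehyde tautomers to the single-isomer tetraol F2. TsCl (2.2 equiv) in pyridine at 0 °C sulfonylates only the two primary hydroxyls to give the bis-tosylate F3. NaH in THF (0 °C → rt) then closes both tetrahydrofuran rings by intramolecular Williamson etherification (5-exo-tet) from the benzylic alkoxides. The C–O bonds at C2 and C6 are never broken, so their configuration is retained, and the route is rejoined at 8.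

Step 6. Acid strong enough to open the hindered, inductively deactivated ketal may also ionise the benzylic ethers and epimerise C2/C6. The fallback sets out from 8 and deactivates the aryl rings before the acid step. TBAF/AcOH in THF gives the bis-phenol acetonide F4. Ac2O in pyridine gives the bis(aryl acetate) F5, whose acetoxy groups stabilise a benzylic cation far less than silyloxy or hydroxy groups. TFA–H2O (9:1) at 0 °C can then cleave the ketal to the diol diacetate F6. K2CO3 in MeOH at 0 °C removes the aryl acetates and arrives at 10.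

**Further compounds**
F1 | step 3 | acetonide tetraol, [(4S,5S)-4,5-bis(hydroxymethyl)-2,2-dimethyl-1,3-dioxolane-4,5-diyl]bis{[3-methoxy-4-(triisopropylsilyloxy)phenyl]methanol}, benzylic epimer mixture | OC[C@@]1(C(O)c2ccc(O[Si](C(C)C)(C(C)C)C(C)C)c(OC)c2)OC(C)(C)O[C@@]1(CO)C(O)c3ccc(O[Si](C(C)C)(C(C)C)C(C)C)c(OC)c3
F2 | step 5 | acetonide tetraol, single isomer with both benzylic carbinols R | OC[C@@]1([C@H](O)c2ccc(O[Si](C(C)C)(C(C)C)C(C)C)c(OC)c2)OC(C)(C)O[C@@]1(CO)[C@H](O)c3ccc(O[Si](C(C)C)(C(C)C)C(C)C)c(OC)c3
F3 | step 5 | bis(primary tosylate) of the acetonide tetraol | Cc1ccc(cc1)S(=O)(=O)OC[C@@]2([C@H](O)c3ccc(O[Si](C(C)C)(C(C)C)C(C)C)c(OC)c3)OC(C)(C)O[C@@]2(COS(=O)(=O)c4ccc(C)cc4)[C@H](O)c5ccc(O[Si](C(C)C)(C(C)C)C(C)C)c(OC)c5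
F4 | step 6 | prinsepiol 1,5-acetonide, (1S,2R,5S,6R)-1,5-(isopropylidenedioxy)-2,6-bis(4-hydroxy-3-methoxyphenyl)-3,7-dioxabicyclo[3.3.0]octane | COc1cc([C@H]2OC[C@]3(OC(C)(C)O4)[C@@H](c5ccc(O)c(OC)c5)OC[C@]234)ccc1O
F5 | step 6 | prinsepiol 1,5-acetonide bis(aryl acetate) | COc1cc([C@H]2OC[C@]3(OC(C)(C)O4)[C@@H](c5ccc(OC(C)=O)c(OC)c5)OC[C@]234)ccc1OC(C)=O
F6 | step 6 | prinsepiol bis(aryl acetate) | COc1cc([C@H]2OC[C@]3(O)[C@@H](c4ccc(OC(C)=O)c(OC)c4)OC[C@]23O)ccc1OC(C)=O
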